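I began with the clock.

| flask | substrate | first nucleophile | second nucleophile | protic impurity | remark | time |
|---|---|---|---|---|---|---|
| ochre | 0.40 M | 3 equiv | 1 equiv | 0.40 M | run made earlier |  |
| blue | 0.40 M | 3 equiv | 0.50 equiv | 0.40 M | run made earlier |  |
| grey | 0.40 M | 3 equiv | 2 equiv | 0.40 M | run made earlier |  |
| elm | 0.40 M | 3.00 equiv | 1.00 equiv | 0.400 M | everything together in a closed stirred flask, run for 30 min | 30 min |
| birch | 0.40 M | 3.00 equiv | 1.00 equiv (fed, over 30.0 min) | 0.400 M | a stirred flask in which second nucleophile is dosed at a steady rate over 30.0 min without added volume, worked up at 30 min | 30 min |
| larch | 0.40 M (fed, over 30.0 min) | 3.00 equiv | 1.00 equiv | 0.400 M | all but substrate at the start; substrate goes in evenly over 30.0 min, the run ends at 30 min | 30 min |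
| ash | 0.40 M | 3.00 equiv | 1.00 equiv | 0.400 M | one stirred flow tank at steady state, fed with the mixture as stated, mean residence time 30 min |  |



| ochre: time / min | ochre: target / % | blue: time / min | blue: target / % | grey: time / min | grey: target / % |
|---|---|---|---|---|---|
| 2.50 | 34 | 6.00 | 43 | 2.50 | 23 |
| 8.00 | 34 | 12.0 | 46 | 8.00 | 23 |
| 15.0 | 32 | 20.0 | 44 | 15.0 | 21 |
| 20.0 | 33 | 25.0 | 46 | 20.0 | 22 |
| 30.0 | 35 | 30.0 | 45 | 30.0 | 22 |

(each reading ± 1.5 percentage points)



- the stated concentrations are those of everything mixed, before any reaction; amounts are the same in each set-up
- the feed brings no volume worth counting
- the earlier runs were made in a closed, stirred flask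



1. the set-up with the highest amount of target at the outlet or at the end, in percent of the substrate put in ("none" if the first two lie within 2 percentage points) (elm / birch / larch / ash / none)
2. amount of target at the outlet or at the end, in percent of the substrate put in, elm
3. amount of target at the outlet or at the end, in percent of the substrate put in, birch
4. amount of target at the outlet or at the end, in percent of the substrate put in, larch
5. amount of target at the outlet or at the end, in percent of the substrate put in, ash



I asked first what the end of a closed flask looked like, and the runs showed it: the ochre run read 34% target at 2.50 min and 35% at 30.0 min, which I took as flat against a scatter of 1.5 percentage points, while the plateau lay at 45% in the blue run with 0.50 equiv of second nucleophile and at 22% in the grey run with 2 equiv. That gave me a ladder. On the fastest rung stood the making of target, which read as over by the first sample of the ochre run, so I gave substrate a life of at most 2.50 min. The dosing time of 30.0 min came next, 12.0 times longer. On the slowest rung stood the target itself, whose readings in each earlier closed run held level within the scatter.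

In a fed flask, then, substrate should sit in a quasi-steady state, and feed rate times life gave 0.0333 M. This estimate of the highest c(substrate) in a fed flask, the standing substrate, was what I carried forward. It told me to expect capture in larch to stretch across the dose and not finish in minutes. In birch, by the same ratio, I reckoned 8.33% of the second nucleophile to enter during one substrate life, so I expected birch well above elm.

The forecast gave 34% for elm, 61% for birch, 33.5% for larch and 36% for ash, with birch best, and held for larch that “the partners deplete along the same path as in batch, so selectivity is unchanged”.

The flasks gave 34.7% for elm, 58.1% for birch, 25.9% for larch and 20.8% for ash, with birch best.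

    substrate → intermediate (k = 0.0150 /s)
    first nucleophile + intermediate → target (k = 0.0250 /M/s)
    second nucleophile + intermediate → other capture product (k = 0.0560 /M/s)
    intermediate → solvolysis product (k = 0.00100 /s)
    target → over-reaction product (k = 8.50 × 10⁻⁷ /s)
    first nucleophile + protic impurity → quenched reagent (k = 0.00280 /M/s)
    substrate + target → side product (k = 0.0460 /M/s)

In larch, c(substrate) peaked at 0.0140 M, below the standing substrate of 0.0333 M, and capture stretched across the dose: the step from first nucleophile and intermediate to target had 19% of its turnover behind it at 6.00 min and the middle of it at 14.7 min. Beside the standing substrate, with 0.046 /M/s, I reckoned for target a half-life of 7.53 min, shorter than the dose. In ash, with the path from substrate and target to side product struck out, the flask gave 51.4% in place of 20.8%, which is 39% of what ash is missing, so this path is a part of the reason and not the main one.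

For one more flask, like larch but with 1.6 M of protic impurity, the same reckoning again gave 0.0333 M and a capture stretched over 30.0 min. That computed flask ended with c(substrate) at 0.0135 M, below the standing substrate, first nucleophile at 2.11% of its charge, and target at 8.15%.

The runs stem from a simulated flask with constants of no real substance; the scatter is artificial.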